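(The data come from a simulation for substances that don't exist; noise was put on by code.)

The pitfall in a dosed flask is to treat the feed as a small delay. What it costs depends on how long the flask stays active, so two times must be held against each other.

| flask | starting material | partner | initiator | remark | time |
|---|---|---|---|---|---|
| north-east | 20 mM | 3 equiv | 0.5 mol% | run made earlier |  |
| north-west | 20 mM | 3 equiv | 0.7 mol% | run made earlier |  |
| south-west | 20 mM | 3 equiv | 1.1 mol% | run made earlier |  |
| Thursday's | 20 mM (fed, over 12.5 min) | 3.00 equiv | 0.5 mol% | a stirred flask in which starting material is dosed at a steady rate over 12.5 min without added volume, worked up at 25 min | 25 min |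
| Monday's | 20 mM | 3.00 equiv (fed, over 12.5 min) | 0.5 mol% | all but partner at the start; partner goes in evenly over 12.5 min, the run ends at 25 min | 25 min |
| Friday's | 20 mM | 3.00 equiv | 0.5 mol% | one stirred flow tank at steady state, fed with the mixture as stated, mean residence time 25 min |  |
| Sunday's | 20 mM | 3.00 equiv | 0.5 mol% | everything together in a closed stirred flask, run for 25 min | 25 min |

| run | time / min | target / % | starting material / % |
|---|---|---|---|
| north-east | 2.00 | 3.9 | 96.7 |
| north-east | 5.00 | 8.1 | 92.3 |
| north-east | 10.0 | 12.7 | 87.0 |
| north-east | 25.0 | 19.0 | 79.7 |
| north-west | 2.50 | 5.3 | 94.8 |
| north-west | 8.00 | 13.7 | 86.1 |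
| north-west | 12.0 | 17.7 | 82.4 |
| north-west | 20.0 | 22.4 | 77.0 |
| south-west | 1.50 | 4.4 | 95.9 |
| south-west | 4.00 | 10.2 | 89.9 |
| south-west | 8.00 | 16.9 | 82.6 |
| south-west | 20.0 | 28.7 | 71.1 |

(each reading ± 0.3 percentage points)

- the set-up with the highest amount of target at the outlet or at the end, in percent of the starting material put in ("none" if the first two lie within 2 percentage points) (Thursday's / Monday's / Friday's / Sunday's / none)
- amount of target at the outlet or at the end, in percent of the starting material put in, Thursday's
- amount of target at the outlet or at the end, in percent of the starting material put in, Monday's
- amount of target at the outlet or at the end, in percent of the starting material put in, Friday's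
- amount of target at the outlet or at the end, in percent of the starting material put in, Sunday's

- the stated concentrations are those of everything mixed, before any reaction; amounts are the same in each set-up
- the numbers in the tables scatter with a standard deviation of 0.3 percentage points
- the feed brings no volume worth counting
- the earlier runs were made in a closed, stirred flask

The first time is the fading time, read from the north-east run. The logarithm of the fraction of starting material left grows by a factor 1.74 from 5.00 min to 10.0 min, where steady first-order activity would give 2.00. If activity falls exponentially, with the fading time as its time constant, that factor gives a fading time of 16.5 min, a reading that carries the scatter of the readings behind it. The second time is the feed time, 12.5 min, and the ratio of feed to fading is 0.759.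

Each portion of starting material works from its arrival onward, so activity is weighted by the fraction already fed. Over a run lasting twice the feed, the weighted integral of activity divided by the unweighted one comes to 61.7%. This is the kept share, the reckoned target of the dosed flask as a fraction of the closed one at the same time. Applied to the north-east reading of 19.0%, it puts Thursday's near 11.7%.

The forecast is higher for Thursday's, at 12.6%, with 13% for Monday's, 17% for Friday's and 19.2% for Sunday's, and it names Sunday's as best. Its ground for Thursday's is that “starting material arrives while the initiator is dying”.

The flasks give 12.6% for Thursday's, 15.7% for Monday's, 16.2% for Friday's and 19.7% for Sunday's, which is the highest.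

    first chain carrier → ended carrier (k = 345 min⁻¹)
    initiator → 2 initiating radical (k = 0.106 min⁻¹)
    starting material + second chain carrier → released group + first chain carrier (k = 3.22 × 10⁵ L mol⁻¹ min⁻¹)
    2 first chain carrier → ended chains B (k = 6.00 × 10⁶ L mol⁻¹ s⁻¹)
    partner + first chain carrier → target + second chain carrier (k = 3.80 × 10⁵ L mol⁻¹ min⁻¹)
    starting material + initiating radical → capped initiator + first chain carrier (k = 5.66 × 10⁵ L mol⁻¹ s⁻¹)
    2 second chain carrier → ended chains A (k = 4.00 × 10⁷ L mol⁻¹ s⁻¹)
    2 partner → self-condensation product (k = 0.247 L mol⁻¹ min⁻¹)

Thursday's keeps 64.0% of Sunday's target, beside the reckoned 61.7%. The feed of 12.5 min lasts nearly twice the initiator's half-life of 6.5 min, and at the end of the feed Thursday's holds 26.6% of its initiator. The neighbour of Thursday's charged with 50 mM of starting material has 7.1% of its initiator left at the end, as Thursday's has 7.1%, and it ends at 19.3% target.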